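## Retrosynthetic overview

1. The target comes from O‑acetylation, chelation‑controlled reduction of a C6 ketone and angeloylation of a 4,5‑epoxy‑3‑hydroxygermacr‑1(10)‑en‑6‑one.
2. The oxirane (last ring formed) comes from alkoxide‑directed nucleophilic epoxidation of the (1(10)E,4E)‑3‑hydroxy dienone; the 4E geometry comes from the 4Z isomer by stannyl conjugate addition and oxidative destannylation.
3. The ten‑membered ring (first ring formed) comes from an anionic oxy‑Cope [3,3] rearrangement of a trans‑1,2‑dialkenylcyclohexenol: C8–C9 is made, C1–C6 is broken, and C1=C10 is set E by a chair transition state.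
4. The dialkenyl carbinol comes from 3‑methylbut‑1‑en‑2‑yllithium (Shapiro) and a 4‑silyloxy‑isopiperitenone, itself made from (S)‑carvone by Luche reduction, silylation and allylic oxidation.
5. The carvone‑derived carbinol carbon becomes C3 and is the only stereocentre carried through the ring expansion; it controls C4/C5, these control C6, and C7 is set by equilibration.

Assumption: germacrane numbering is used for the ten‑membered compounds (ring C1–C10, C14 on C10, C15 on C4, isopropyl on C7, oxygens on C3 and C6, oxirane C4–C5); the target is then (1(10)E,3S,4R,5R,6R,7S) with a (Z)‑2‑methylbut‑2‑enoate (angelate) on O3, and 2,4,6‑triisopropylbenzenesulfonohydrazide is taken as a catalogue item.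

## Route

Step 1
Reactants: 1 (S)‑(+)‑carvone
Product: 2 (1S,5S)‑cis‑carveol
Conditions: NaBH4, CeCl3·7H2O, MeOH, 0 °C
Reagents that add atoms: none
Why: Luche 1,2‑reduction; hydride adds axially on the face opposite the pseudo‑equatorial isopropenyl group, giving the 1,3‑cis alcohol whose new (S) carbinol centre becomes C3 of the target.

Step 2
Reactants: 2 (1S,5S)‑cis‑carveol
Product: 3 tert‑butyldimethylsilyl ether of 2
Conditions: TBSCl, imidazole, DMF, rt
Reagents that add atoms: tert‑butyldimethylsilyl chloride, CC(C)(C)[Si](C)(C)Cl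
Why: Standard O‑silylation gives an ether that survives organolithium, KH and stannyllithium; no stereocentre is touched.

Step 3
Reactants: 3 tert‑butyldimethylsilyl ether of 2
Product: 4 (4S,6S)‑4‑[(tert‑butyldimethylsilyl)oxy]‑3‑methyl‑6‑(prop‑1‑en‑2‑yl)cyclohex‑2‑en‑1‑one
Conditions: CrO3, 3,5‑dimethylpyrazole, CH2Cl2, −20 °C
Reagents that add atoms: chromium trioxide, O=[Cr](=O)=O
Why: Allylic C–H oxidation by the hexavalent chromium–pyrazole complex occurs at the only free allylic methylene of the trisubstituted ring olefin, leaving the less reactive isopropenyl group and both stereocentres untouched.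

Step 4
Reactants: 5 3‑methylbutan‑2‑one; 6 2,4,6‑tri(propan‑2‑yl)benzenesulfonohydrazide
Product: 7 N'‑[(2E)‑3‑methylbutan‑2‑ylidene]‑2,4,6‑tri(propan‑2‑yl)benzenesulfonohydrazide
Conditions: MeOH, cat. HCl, rt, crystallise
Reagents that add atoms: none
Why: Hydrazone condensation; the E isomer (N–N anti to isopropyl) crystallises and places the methyl group syn to nitrogen for the next step.

Step 5
Reactants: 7 N'‑[(2E)‑3‑methylbutan‑2‑ylidene]‑2,4,6‑tri(propan‑2‑yl)benzenesulfonohydrazide; 4 (4S,6S)‑4‑[(tert‑butyldimethylsilyl)oxy]‑3‑methyl‑6‑(prop‑1‑en‑2‑yl)cyclohex‑2‑en‑1‑one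
Product: 9 (1S,4S,6S)‑4‑[(tert‑butyldimethylsilyl)oxy]‑3‑methyl‑1‑(3‑methylbut‑1‑en‑2‑yl)‑6‑(prop‑1‑en‑2‑yl)cyclohex‑2‑en‑1‑ol, via 3‑methylbut‑1‑en‑2‑yllithium 8 (not isolated)
Conditions: 7 (1.5 equiv), n‑BuLi (2.1 equiv per 7), THF, −78 → 0 °C; then 4, −78 °C; NH4Cl aq
Reagents that add atoms: none
Why: Shapiro reaction (deprotonation at N–H and at the methyl group, loss of sulfinate and N2) gives the 2‑lithioalkene, which adds 1,2 to the enone on the face opposite the isopropenyl and silyloxy groups, so the new alkenyl group is trans to isopropenyl (carbinol carbon S, destroyed in step 6).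

Step 6
Reactants: 9 (1S,4S,6S)‑dialkenyl carbinol
Product: 12 (1(10)E,4Z,3S)‑3‑[(tert‑butyldimethylsilyl)oxy]germacra‑1(10),4‑dien‑6‑one (C7 epimer mixture), via potassium alkoxide 10 (not isolated), via potassium enolate 11 (not isolated)
Conditions: KH, 18‑crown‑6, THF, 0 → 25 °C; NH4Cl aq, −78 °C
Reagents that add atoms: none
Why: Anionic oxy‑Cope [3,3]‑sigmatropic rearrangement through a chair transition state with both alkenyl groups equatorial forms C8–C9, breaks C1–C6 and gives the E C1=C10 bond plus the C6 enolate (the driving force); C4=C5 keeps its Z geometry from the six‑membered ring, and C7 is formed unselectively on protonation and corrected in step 10.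

Step 7
Reactants: 12 (1(10)E,4Z,3S)‑dienone
Product: 14 (1(10)E,3S)‑3‑[(tert‑butyldimethylsilyl)oxy]‑4‑(trimethylstannyl)germacr‑1(10)‑en‑6‑one (mixture at C4 and C7), via lithium enolate 13 (not isolated)
Conditions: Me3SnLi (from Me3SnSnMe3, MeLi), THF, −78 °C; NH4Cl aq
Reagents that add atoms: trimethylstannyllithium, [Li][Sn](C)(C)C
Why: Conjugate (1,4) addition of the stannyl anion to the β,β‑disubstituted enone saturates C4–C5 so the ring can relax; the new C4 centre is lost again in step 8.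

Step 8
Reactants: 14 β‑stannyl ketone
Product: 15 (1(10)E,4E,3S)‑3‑[(tert‑butyldimethylsilyl)oxy]germacra‑1(10),4‑dien‑6‑one (C7 epimer mixture)
Conditions: CrO3·2C5H5N, CH2Cl2, 0 °C → rt; Et3N‑deactivated silica, keep below 30 °C
Reagents that add atoms: none
Why: Oxidative destannylation: hexavalent chromium attacks the tertiary C–Sn bond and the C5 proton is lost toward the carbonyl from the relaxed conformer with C3 and C6 antiperiplanar about C4–C5, so the enone returns as the kinetic 4E isomer, which this non‑basic, non‑nucleophilic medium does not convert to the more stable 4Z form.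

Step 9
Reactants: 15 (1(10)E,4E,3S)‑silyloxy dienone
Product: 16 (1(10)E,4E,3S)‑3‑hydroxygermacra‑1(10),4‑dien‑6‑one (C7 epimer mixture)
Conditions: Bu4NF, AcOH (1:1), THF, 0 °C → rt
Reagents that add atoms: none
Why: Fluoride cleavage of the Si–O bond under buffered conditions frees the C3 hydroxyl for direction of the next step; the 4E geometry prevents hemiketal formation with the C6 ketone, and C3 is untouched.

Step 10
Reactants: 16 (1(10)E,4E,3S)‑hydroxy dienone
Product: 18 (1(10)E,3S,4R,5S,7S)‑4,5‑epoxy‑3‑hydroxygermacr‑1(10)‑en‑6‑one, via epoxy ketone epimer mixture 17 (not isolated)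
Conditions: t‑BuOOLi (3 equiv, from t‑BuOOH, n‑BuLi), THF, −20 → 0 °C; NH4Cl aq; then DBU, CH2Cl2, rt
Reagents that add atoms: tert‑butyl hydroperoxide (as its lithium salt), CC(C)(C)OO
Why: Weitz–Scheffer nucleophilic epoxidation, selective for the enone over C1=C10, in which the C3 lithium alkoxide delivers the peroxide to C4 on the exposed face syn to O3 and the enolate closes before C4–C5 rotation, giving the trans (4R,5S) oxirane; DBU then equilibrates the enolisable C7 to the epimer with pseudo‑equatorial isopropyl (7S).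

Step 11
Reactants: 18 (3S,4R,5S,7S)‑epoxy hydroxy ketone
Product: 19 (1(10)E,3S,4R,5S,7S)‑3‑{[(2Z)‑2‑methylbut‑2‑enoyl]oxy}‑4,5‑epoxygermacr‑1(10)‑en‑6‑one
Conditions: angelic acid, 2,4,6‑trichlorobenzoyl chloride, Et3N, toluene, rt; then 18, 75 °C
Reagents that add atoms: angelic acid [(2Z)‑2‑methylbut‑2‑enoic acid], C/C=C(/C)C(=O)O
Why: Yamaguchi‑type esterification through the mixed anhydride without a nucleophilic catalyst acylates the pseudo‑equatorial C3 hydroxyl while keeping the Z geometry of the angelate; the reaction is at oxygen, so C3 is retained.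

Step 12
Reactants: 19 angelate epoxy ketone
Product: 20 (1(10)E,3S,4R,5R,6R,7S)‑3‑{[(2Z)‑2‑methylbut‑2‑enoyl]oxy}‑4,5‑epoxygermacr‑1(10)‑en‑6‑ol
Conditions: Zn(BH4)2, Et2O, −20 → 0 °C
Reagents that add atoms: none
Why: Chelation‑controlled reduction of an α,β‑epoxy ketone: zinc bridges the carbonyl and oxirane oxygens and hydride enters anti to C4, from outside the ring and past H7, giving the anti epoxy alcohol (6R) without touching the conjugated ester.

Step 13
Reactants: 20 epoxy alcohol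
Product: 21 target, (1(10)E,3S,4R,5R,6R,7S)‑6‑acetoxy‑3‑{[(2Z)‑2‑methylbut‑2‑enoyl]oxy}‑4,5‑epoxygermacr‑1(10)‑ene
Conditions: Ac2O, pyridine, cat. DMAP, CH2Cl2, 0 °C → rt
Reagents that add atoms: acetic anhydride, CC(=O)OC(C)=O
Why: DMAP‑catalysed O‑acetylation of the hindered pseudo‑axial C6 hydroxyl under mild base, with retention at C6 and no effect on the oxirane or the angelate.

## Compound list

1 | (S)‑(+)‑carvone, (5S)‑2‑methyl‑5‑(prop‑1‑en‑2‑yl)cyclohex‑2‑en‑1‑one | CC1=CC[C@@H](CC1=O)C(C)=C | starting material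
2 | (1S,5S)‑cis‑carveol (OH cis to isopropenyl) | CC1=CC[C@@H](C[C@@H]1O)C(C)=C | intermediate
3 | tert‑butyldimethyl{[(1S,5S)‑2‑methyl‑5‑(prop‑1‑en‑2‑yl)cyclohex‑2‑en‑1‑yl]oxy}silane | CC1=CC[C@@H](C[C@@H]1O[Si](C)(C)C(C)(C)C)C(C)=C | intermediate
4 | (4S,6S)‑4‑[(tert‑butyldimethylsilyl)oxy]‑3‑methyl‑6‑(prop‑1‑en‑2‑yl)cyclohex‑2‑en‑1‑one | CC1=CC(=O)[C@@H](C[C@@H]1O[Si](C)(C)C(C)(C)C)C(C)=C | intermediate
5 | 3‑methylbutan‑2‑one | CC(=O)C(C)C | starting material
6 | 2,4,6‑tri(propan‑2‑yl)benzenesulfonohydrazide | NNS(=O)(=O)c1c(C(C)C)cc(C(C)C)cc1C(C)C | starting material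
7 | N'‑[(2E)‑3‑methylbutan‑2‑ylidene]‑2,4,6‑tri(propan‑2‑yl)benzenesulfonohydrazide | CC(C)/C(C)=N/NS(=O)(=O)c1c(C(C)C)cc(C(C)C)cc1C(C)C | intermediate
8 | 3‑methylbut‑1‑en‑2‑yllithium | [Li]C(=C)C(C)C | intermediate
9 | (1S,4S,6S)‑4‑[(tert‑butyldimethylsilyl)oxy]‑3‑methyl‑1‑(3‑methylbut‑1‑en‑2‑yl)‑6‑(prop‑1‑en‑2‑yl)cyclohex‑2‑en‑1‑ol (OH cis to isopropenyl and to OTBS) | CC1=C[C@@](O)(C(=C)C(C)C)[C@@H](C[C@@H]1O[Si](C)(C)C(C)(C)C)C(C)=C | intermediate
10 | potassium alkoxide of 9 | CC1=C[C@@]([O-])(C(=C)C(C)C)[C@@H](C[C@@H]1O[Si](C)(C)C(C)(C)C)C(C)=C.[K+] | intermediate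
11 | potassium (1(10)E,4Z,6E,3S)‑3‑[(tert‑butyldimethylsilyl)oxy]germacra‑1(10),4,6‑trien‑6‑olate | CC(C)(C)[Si](C)(C)O[C@H]1C/C=C(\C)CC/C(C(C)C)=C(\[O-])/C=C1/C.[K+] | intermediate
12 | (1(10)E,4Z,3S)‑3‑[(tert‑butyldimethylsilyl)oxy]germacra‑1(10),4‑dien‑6‑one, 7RS | CC(C)(C)[Si](C)(C)O[C@H]1C/C=C(\C)CCC(C(C)C)C(=O)/C=C1/C | intermediate
13 | lithium (1(10)E,3S)‑3‑[(tert‑butyldimethylsilyl)oxy]‑4‑(trimethylstannyl)germacra‑1(10),5‑dien‑6‑olate | CC(C)(C)[Si](C)(C)O[C@H]1C/C=C(\C)CCC(C(C)C)C([O-])=CC1(C)[Sn](C)(C)C.[Li+] | intermediate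
14 | (1(10)E,3S)‑3‑[(tert‑butyldimethylsilyl)oxy]‑4‑(trimethylstannyl)germacr‑1(10)‑en‑6‑one, 4RS,7RS | CC(C)(C)[Si](C)(C)O[C@H]1C/C=C(\C)CCC(C(C)C)C(=O)CC1(C)[Sn](C)(C)C | intermediate
15 | (1(10)E,4E,3S)‑3‑[(tert‑butyldimethylsilyl)oxy]germacra‑1(10),4‑dien‑6‑one, 7RS | CC(C)(C)[Si](C)(C)O[C@H]1C/C=C(\C)CCC(C(C)C)C(=O)/C=C1\C | intermediate
16 | (1(10)E,4E,3S)‑3‑hydroxygermacra‑1(10),4‑dien‑6‑one, 7RS | O[C@H]1C/C=C(\C)CCC(C(C)C)C(=O)/C=C1\C | intermediate
17 | (1(10)E,3S,4R,5S)‑4,5‑epoxy‑3‑hydroxygermacr‑1(10)‑en‑6‑one, 7RS | O[C@H]1C/C=C(\C)CCC(C(C)C)C(=O)[C@H]2O[C@]12C | intermediate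
18 | (1(10)E,3S,4R,5S,7S)‑4,5‑epoxy‑3‑hydroxygermacr‑1(10)‑en‑6‑one | O[C@H]1C/C=C(\C)CC[C@@H](C(C)C)C(=O)[C@H]2O[C@]12C | intermediate
19 | (1(10)E,3S,4R,5S,7S)‑3‑{[(2Z)‑2‑methylbut‑2‑enoyl]oxy}‑4,5‑epoxygermacr‑1(10)‑en‑6‑one | C/C=C(/C)C(=O)O[C@H]1C/C=C(\C)CC[C@@H](C(C)C)C(=O)[C@H]2O[C@]12C | intermediate
20 | (1(10)E,3S,4R,5R,6R,7S)‑3‑{[(2Z)‑2‑methylbut‑2‑enoyl]oxy}‑4,5‑epoxygermacr‑1(10)‑en‑6‑ol | C/C=C(/C)C(=O)O[C@H]1C/C=C(\C)CC[C@@H](C(C)C)[C@@H](O)[C@H]2O[C@]12C | intermediate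
21 | (1(10)E,3S,4R,5R,6R,7S)‑6‑acetoxy‑3‑{[(2Z)‑2‑methylbut‑2‑enoyl]oxy}‑4,5‑epoxygermacr‑1(10)‑ene | C/C=C(/C)C(=O)O[C@H]1C/C=C(\C)CC[C@@H](C(C)C)[C@@H](OC(C)=O)[C@H]2O[C@]12C | target

## Step count and weak points

Total: 13 steps. Longest linear sequence: 12 steps (1 → 21 through steps 1–3 and 5–13; step 4 is a one‑step side branch).

Step 8 (most likely to fail). Z cyclodecenones are more stable than E, so the E enone must come from a kinetic elimination, and the vicinal silyloxy group could be lost with tin instead. The fallback sets out from 12 and comes back at 15. RhCl(PPh3)3‑catalysed 1,4‑hydrosilylation of 12 with Et3SiH gives the C5=C6 triethylsilyl enol ether F3 regiospecifically. Saegusa–Ito dehydrogenation of F3 with Pd(OAc)2 in MeCN then restores C4=C5 by syn β‑hydride elimination from the C5‑bound palladium enolate; as in other syn eliminations of cyclodecyl systems, the transoid arrangement of C3 and C6 is preferred and gives 15.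

Step 10. The C3 alkoxide has to deliver the peroxide to the correct face, and the C7 equilibrium has to favour 7S.

Step 3. Over‑oxidation, attack at the isopropenyl group, or attack at the silyloxy‑bearing carbon can compete with the wanted C–H oxidation. The fallback sets out from 3 and comes back at 4. Sensitised photo‑oxygenation (O2, tetraphenylporphyrin, hν, CH2Cl2, 0 °C; Schenck ene reaction) shifts the ring double bond and gives the tertiary allylic hydroperoxide F1, which PPh3 reduces to the tertiary allylic alcohol F2. Pyridinium chlorochromate ([C5H5NH][CrO3Cl], CH2Cl2) then effects the oxidative 1,3‑transposition (allylic chromate [3,3] shift, then oxidation) to 4. The oxygen is thus placed on the methyl‑bearing carbon and moved by a sigmatropic shift, not by direct C–H oxidation; regioisomeric ene products are removed at F2.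

## Further compounds

F1 | step 3 | (1RS,4R,6S)‑6‑[(tert‑butyldimethylsilyl)oxy]‑1‑methyl‑4‑(prop‑1‑en‑2‑yl)cyclohex‑2‑en‑1‑yl hydroperoxide | CC1(OO)C=C[C@@H](C[C@@H]1O[Si](C)(C)C(C)(C)C)C(C)=C
F2 | step 3 | (1RS,4R,6S)‑6‑[(tert‑butyldimethylsilyl)oxy]‑1‑methyl‑4‑(prop‑1‑en‑2‑yl)cyclohex‑2‑en‑1‑ol | CC1(O)C=C[C@@H](C[C@@H]1O[Si](C)(C)C(C)(C)C)C(C)=C
F3 | step 8 | (1(10)E,3S)‑3‑[(tert‑butyldimethylsilyl)oxy]‑6‑[(triethylsilyl)oxy]germacra‑1(10),5‑diene, 4RS,7RS | CC(C)(C)[Si](C)(C)O[C@H]1C/C=C(\C)CCC(C(C)C)C(O[Si](CC)(CC)CC)=CC1C
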